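How much target can stand in this flask late in the hour, at 1.0 h? First, what is on the bench.

- spring: starting material 20 mM; second substrate 40 mM; free catalyst 40 µM; the very flask that is asked about, followed so far
- flask: starting material 20 mM; second substrate 40.0 mM; free catalyst 40 µM; time 1.0 h

spring run (percent of the starting material charged): time / min: target / % = 0.417: 1.3; 1.00: 4.1; 2.00: 7.3; 3.00: 9.6; 4.00: 12.8; 6.00: 18.3; 8.00: 22.5

(scatter of a reading: 0.5 percentage points)

1. time, not beyond 1.0 h, at which the flask holds most target
2. the amount of target, in percent of the starting material charged, at that time
3. the first time at which target reaches 52%, in the same percent

- a species is counted by the starting material in it: one side product counts as two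
- the earlier runs were read with a standard deviation of 0.5 percentage points
- steps thought possible: starting material + free catalyst <-> catalyst intermediate A; catalyst intermediate A -> free catalyst + target; second substrate + free catalyst <-> catalyst intermediate B; catalyst intermediate B -> free catalyst + second product; starting material -> decomposition product; starting material + target -> side product

Which steps are possible? Starting material binds free catalyst as catalyst intermediate A, which releases target. Second substrate binds free catalyst as catalyst intermediate B, which releases second product. Starting material can also decompose, or combine with target to give side product.

What do the readings yield? If free catalyst keeps a steady share, starting material follows a first-order law. My working figure is 0.0319 min⁻¹: this is k′, the pseudo-first-order constant, minus the natural logarithm of the fraction of the charge not yet found as target, divided by time, read at 8.00 min.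

Does it drift? The reading at 4.00 min gives 0.0342 min⁻¹, so with a scatter of 0.5 percentage points I see no clear drift.

What follows? With k′ steady and no loss, 14.8% of the starting material remains at 1.0 h, target stands at 85.2%, and the asked level falls at 0.384 h.

But doesn't side product eat target? It does. With k′ steady, the making goes as starting material and that loss as starting material times target, so making over loss falls as target grows. The readings give no size for that ratio. Taking it to stay above one, I commit to a maximum at the end of the hour, target somewhat under my figure, and the level somewhat later.

The forecast gives 68% at 1 h and the level at 0.47 h, holding that “it should keep rising, or at worst plateau”. Its target is lower than mine.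

The flask gives 74.9% at 1.00 h and the level at 0.421 h.

    starting material + free catalyst ⇌ catalyst intermediate A (K = 22.3 L mol⁻¹, k = 4850 L mol⁻¹ min⁻¹)
    catalyst intermediate A → free catalyst + target (k = 346 min⁻¹)
    second substrate + free catalyst ⇌ catalyst intermediate B (K = 190 L mol⁻¹, k = 524 L mol⁻¹ min⁻¹)
    catalyst intermediate B → free catalyst + second product (k = 5.35 min⁻¹)
    starting material → decomposition product (k = 3.53 × 10⁻⁵ min⁻¹)
    starting material + target → side product (k = 0.440 L mol⁻¹ min⁻¹)

Here 9.04% of the starting material remained, against the 14.8% from k′, while free catalyst went from 27.3% at 0.100 h to 33.0% at 1.00 h. The neighbour flask charged with 160 mM of second substrate ended with 9.37% free catalyst. Scaling k′ by that end share against the 27.3% free catalyst that this flask held at 0.100 h, within the span of the readings, gives 0.0109 min⁻¹, hence 52.0% of the starting material left at 1.0 h. That neighbour flask held 46.4% of its starting material, with 38.3% target.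

The runs are simulated on assumed constants; noise was put on by code.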